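## Structural features

16 is an achiral pentamer: five benzene rings A to E joined in a row by four diaryl ether oxygens O1 to O4, with eleven free phenolic hydroxyls and no stereocentre, so no stereochemical relationship has to be set. Ring A is a 3,5-dihydroxyphenoxy group. Rings B, C, D and E are each oxygenated at C1, C2, C4 and C6, so C1 of each carries an ether oxygen lying between two oxygenated carbons. O1 joins C1 of ring A to C1 of ring B, O2 joins C6 of ring B to C1 of ring C, O3 joins C4 of ring C to C1 of ring D, and O4 joins C6 of ring D to C1 of ring E. The free polyphenol is very electron-rich and is oxidised by air once deprotonated, so the hydroxyls are best kept as methyl ethers until the last step, which should be acidic and oxygen-free. The real difficulty is the ether bonds: each of O1 to O4 sits on a carbon with two ortho oxygen substituents, and O2 and O4 join such a carbon to a second ortho-substituted carbon, where metal-mediated arylation is weakest. The key step exploits the pattern of ring B: oxygens on C1 and C4 para to each other, with the C2 hydroxyl and O2 on C6 on the two carbons flanking C1. This is a 2,6-dioxygenated 1,4-benzoquinone, whose C2 and C6 are electrophilic; ring D repeats the pattern, with O4 on C6.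

## Logic of the disconnections

16 to 15: the eleven O–CH3 bonds are cut. One protecting group covers every hydroxyl and is the one that 2, 7 and 10 already carry. 15 is air-stable and can be purified on silica. The forward step must cleave all eleven alkyl ethers without touching the four diaryl ethers and must end acidic and oxygen-free.

15 to 8 and 14: the bond from O3 to C4 of ring C is cut. C1 of ring D has both ortho positions oxygenated, so it cannot be an aryne carbon or a workable aryl halide; O3 therefore stays on ring D as a phenol, and C4 of ring C, which has two ortho hydrogens, carries bromine. The cut divides the molecule into a three-ring and a two-ring piece. The forward step is a copper-catalysed arylation of a hindered, oxidisable phenol, and the C–Br bond of 8 has to survive every earlier step.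

8 to 6 and 7: the bond from O1 to C1 of ring A is cut, with the same polarity (oxygen on the flanked C1 of ring B, ring A as the aryl donor). Ring A as a boronic acid allows an oxidative coupling at room temperature that leaves C–Br alone. The step must arylate a di-ortho-substituted phenol without oxidising it.

6 to 5 to 4: the O–CH3 bond on C4 of ring B is cut, then the oxidation level is raised to the quinone. The two hydroxyls of 5 differ: the one on C4 is open and more acidic, the one on C1 is buried, so the methyl group can go to C4 and leave C1 for ring A. The forward steps need a clean two-electron reduction and a mono-selective alkylation with air excluded.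

4 to 1 and 2 by way of 3: the C2–O(methyl) and C6–O2 bonds of ring B are cut. With the C1 and C4 oxygens as carbonyls, C2 and C6 become acceptor carbons carrying chloride, so the whole oxygen pattern of ring B and the most hindered ether bond come from a symmetrical quinone and no ortho-substituted aryl halide is needed. The forward step must put one alkoxide and one aryloxide on 1 in sequence, at the chlorine-bearing carbons only.

14 to 13 to 12 to 9 and 10 by way of 11: the same three cuts on ring D (O–CH3 on C4, C2–O(methyl), C6–O4). Ring D has the oxygen pattern of ring B, so O4 is made as O2 is, with 9 in the place that 1 takes for ring B and bromide as the leaving group. The demands are those of the ring B sequence, with a more electron-rich phenoxide.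

## Other disconnections considered

Alternative 1: The cut is at C2–C3 and C5–C6 of ring E, which is built last.
- Forward step: the aryloxymalonate A2 (the octa-O-methyl A–D tetramer with a malonate on the C6 oxygen of ring D) and diethyl 3-oxopentanedioate A3 condense under an ethoxide base. The two methylene carbons of A3 acylate on the two ester groups of A2 and close ring E as the phloroglucinol diester A1. Ester hydrolysis, decarboxylation and cleavage of eight methyl ethers would follow.
- In favour: O4 exists beforehand as an sp3 C–O bond, so C1 of ring E, the most crowded aryl carbon, is never arylated, and the three ring E hydroxyls appear unprotected.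
- Against: A2 is deprotonated first at its own α-carbon, which makes its esters poor acceptors, and A3 condenses with itself under alkoxide. A1 needs extra steps to lose its esters. The step is the last ring-forming event on the most valuable intermediate, and the three hindered ether bonds of the A–D tetramer are left to other methods.
- Comparison: both plans draw a tetraoxygenated ring from carbonyl precursors, but the chosen plan does so for rings B and D and forms O2 and O4 in the same operation, whereas A1 contains no new ether bond. A double Claisen condensation on a large substrate is less predictable than halide displacement on a quinone, and the route is longer and linear. Alternative 1 is the better plan in that three of eleven hydroxyls never need protection, and the equal of the chosen plan in forming O4 without a transition metal.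

Alternative 2: The cut is at the three C4–O bonds of rings B, D and E, traced back to acetyl groups.
- Forward step: a bicarbonate-buffered aromatic peracid converts the tris(methyl ketone) A5 into the tris(acetate) A4 by Baeyer–Villiger aryl migration. Acetate cleavage and cleavage of eight methyl ethers follow.
- In favour: before the oxidation each acetyl group activates the para carbon C1 of its ring for fluoride displacement, so O1, O3 and O4 could be made by SNAr with the crowded carbon as electrophile. The para aryloxy group helps migration, and three oxygens are set at once.
- Against: C6 of ring B is meta to the acetyl group and ring C carries none, so O2 gains nothing. A fluoride flanked by two alkoxy groups and activated by a single acetyl is displaced slowly. The peracid meets the complete, highly electron-rich pentamer, where ring hydroxylation can compete, and aryl methyl ketones are sluggish substrates.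
- Comparison: the chosen plan has the C4 oxygens of rings B and D in the quinone from the start, whereas A4 receives them last. An electrophilic oxidant at the end contrasts with a single mild reduction early. Each C4 oxygen costs an acetyl group, an oxidation and an ester cleavage, so the route is longer. The SNAr polarity of Alternative 2 (hindered carbon as electrophile, unhindered phenoxide) is better for O1 and O3 than the copper couplings of steps 4 and 8.

Alternative 3: The cut is at C3–C4 of ring A, which is made from a pyranone.
- Forward step: a lithium silylamide base deprotonates the C6 methyl group of the pyranone A7. The anion opens the lactone to a ketene–enolate and recloses through carbon on the former lactone carbonyl, giving the resorcinol A6 after tautomerisation.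
- In favour: O1 would be made earlier by addition–elimination of the flanked ring B phenoxide on a vinylogous acyl carbon, the same kind of metal-free substitution as in the chosen key step, and the ring A hydroxyls arise unprotected.
- Against: the site of deprotonation is not secured, the 4-aryloxy group is a leaving group on a vinylogous ester, and the ketene–enolate can oligomerise. The effort goes into the one ring that can be bought complete (7). A6 has two free hydroxyls to protect before O2, O3 and O4 are made, and its benzyloxy group on C6 of ring B leaves the bond to the flanked C1 of ring C unsolved.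
- Comparison: Alternative 3 solves the least demanding end of the molecule, the chosen plan the two internal tetraoxygenated rings. The ether-forming mechanism is equal in kind, but the ring transformation adds an uncertain anionic step, and protection steps make the route longer. Alternative 3 is better on one point: O1 would be formed without copper at a hindered phenol, which step 4 of the chosen plan has to do.

Key step: step 1

Remark on the chemistry: the C4 substituent of ring C is a spectator in the quinone substitution and is taken as bromine, not as a protected hydroxyl. O3 has to come from the flanked hydroxyl on C1 of ring D, so C4 of ring C must be the electrophile; the two bonds formed and the 2-aryloxy-6-methoxyquinone framework are unchanged.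

## Steps

Step 1
Reactants: 1 2,6-dichloro-1,4-benzoquinone; 2 4-bromo-2,6-dimethoxyphenol
Product: 4 2-(4-bromo-2,6-dimethoxyphenoxy)-6-methoxy-1,4-benzoquinone, via 2-chloro-6-methoxy-1,4-benzoquinone 3 (not isolated)
Conditions: NaOMe (1.0 equiv, in MeOH), THF, −78 to −40 °C; then 2 premixed with NaH (1.0 equiv) in THF, −40 to 0 °C; AcOH quench
Reagents that add atoms: NaOMe (sodium methoxide), C[O-].[Na+]
Why: Methoxide adds to C2 of 1 (the chlorine-bearing carbon β to the C4 carbonyl), the enolate expels chloride and 3 results; the phenoxide of 2 repeats this at the remaining C–Cl carbon to give 4, so the C2–O and C6–O2 bonds of ring B both form by addition–elimination. The closest known reaction type is the replacement of halide in halo-1,4-benzoquinones and halonaphthoquinones by alkoxides and aryloxides (vinylogous acyl substitution). No ring is closed and no stereocentre is formed. Single methoxylation should follow from one equivalent at −78 °C and from the methoxy group of 3 donating into the C4 carbonyl, which makes the second substitution slower than the first. Attack at the chlorine-bearing carbon and not at C3 or C5, and loss of chloride and not of methoxide in the second stage, rest on chloride being the only good leaving group: only the ipso adduct returns to a quinone without a redox step. Electron transfer from the phenoxide to the quinone is held back by the order of addition (3 is a weaker oxidant than 1), the low temperature and the para bromine, which makes the phenoxide of 2 a poorer reductant than a 4-alkoxyphenoxide. The phenoxide can react only at oxygen because its ortho and para carbons are substituted, and its two ortho methoxy groups are tolerated because an unhindered trigonal carbon is attacked from above the ring plane.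

Step 2
Reactants: 4 2-(4-bromo-2,6-dimethoxyphenoxy)-6-methoxy-1,4-benzoquinone
Product: 5 2-(4-bromo-2,6-dimethoxyphenoxy)-6-methoxybenzene-1,4-diol
Conditions: Na2S2O4 (3 equiv), EtOAc/H2O, rt, Ar
Reagents that add atoms: none
Why: Dithionite reduction of a quinone to its hydroquinone is fast and leaves the aryl bromide and the ethers untouched; 5 is air-sensitive and should be carried on at once.

Step 3
Reactants: 5 2-(4-bromo-2,6-dimethoxyphenoxy)-6-methoxybenzene-1,4-diol
Product: 6 2-(4-bromo-2,6-dimethoxyphenoxy)-4,6-dimethoxyphenol
Conditions: MeI (1.05 equiv), K2CO3 (1.0 equiv), degassed DMF, 0 °C to rt, Ar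
Reagents that add atoms: iodomethane, CI
Why: Williamson alkylation with one equivalent of base should take place at the C4 hydroxyl, which is the more acidic (meta to two oxygens) and has two ortho hydrogens. The C1 hydroxyl is buried between the methoxy and aryloxy groups and hydrogen-bonded to them.

Step 4
Reactants: 6 2-(4-bromo-2,6-dimethoxyphenoxy)-4,6-dimethoxyphenol; 7 3,5-dimethoxyphenylboronic acid
Product: 8 1-(4-bromo-2,6-dimethoxyphenoxy)-2-(3,5-dimethoxyphenoxy)-3,5-dimethoxybenzene
Conditions: 7 (2.5 equiv), Cu(OAc)2 (2 equiv), pyridine (5 equiv), 4 Å MS, CH2Cl2, dry air, rt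
Reagents that add atoms: none
Why: Chan–Lam coupling forms O1 from the flanked phenol and the boronic acid at room temperature, where the C–Br bond on ring C cannot enter copper chemistry; the reaction type is established for 2,6-disubstituted phenols, and excess 7 offsets protodeboronation.

Step 5
Reactants: 9 2,6-dibromo-1,4-benzoquinone; 10 2,4,6-trimethoxyphenol
Product: 12 2-methoxy-6-(2,4,6-trimethoxyphenoxy)-1,4-benzoquinone, via 2-bromo-6-methoxy-1,4-benzoquinone 11 (not isolated)
Conditions: NaOMe (1.0 equiv, in MeOH), THF, −78 to −40 °C; then 10 premixed with NaH (1.0 equiv) in THF, −78 to 0 °C; AcOH quench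
Reagents that add atoms: NaOMe (sodium methoxide), C[O-].[Na+]
Why: The same double addition–elimination on a 2,6-dihalo-1,4-benzoquinone as in step 1 builds ring D and O4, here with bromide, which should leave the enolate adduct at least as readily as chloride. The phenoxide of 10 is a stronger reductant than that of 2, so it is added cold to 11 already formed, and with its ortho and para carbons blocked it can react only at oxygen.

Step 6
Reactants: 12 2-methoxy-6-(2,4,6-trimethoxyphenoxy)-1,4-benzoquinone
Product: 13 2-methoxy-6-(2,4,6-trimethoxyphenoxy)benzene-1,4-diol
Conditions: Na2S2O4 (3 equiv), EtOAc/H2O, rt, Ar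
Reagents that add atoms: none
Why: Dithionite reduction of the quinone as in step 2; the hydroquinone is used without delay.

Step 7
Reactants: 13 2-methoxy-6-(2,4,6-trimethoxyphenoxy)benzene-1,4-diol
Product: 14 2,4-dimethoxy-6-(2,4,6-trimethoxyphenoxy)phenol
Conditions: MeI (1.05 equiv), K2CO3 (1.0 equiv), degassed DMF, 0 °C to rt, Ar
Reagents that add atoms: iodomethane, CI
Why: Williamson alkylation at the open, more acidic C4 hydroxyl as in step 3, leaving the flanked C1 hydroxyl of ring D for the fragment coupling.

Step 8
Reactants: 8 1-(4-bromo-2,6-dimethoxyphenoxy)-2-(3,5-dimethoxyphenoxy)-3,5-dimethoxybenzene; 14 2,4-dimethoxy-6-(2,4,6-trimethoxyphenoxy)phenol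
Product: 15 2-(3,5-dimethoxyphenoxy)-1,5-dimethoxy-3-{4-[2,4-dimethoxy-6-(2,4,6-trimethoxyphenoxy)phenoxy]-2,6-dimethoxyphenoxy}benzene
Conditions: CuI (20 mol %), picolinic acid (40 mol %), K3PO4 (2 equiv), 14 (1.3 equiv), DMSO, 95 °C, Ar
Reagents that add atoms: none
Why: Copper-catalysed Ullmann ether synthesis with a picolinate ligand forms O3; the bromide on C4 of ring C has two ortho hydrogens, so all steric demand lies in the phenoxide of 14, the combination this catalyst type is suited to. Methyl and diaryl ethers are inert to K3PO4 in DMSO.

Step 9
Reactants: 15 2-(3,5-dimethoxyphenoxy)-1,5-dimethoxy-3-{4-[2,4-dimethoxy-6-(2,4,6-trimethoxyphenoxy)phenoxy]-2,6-dimethoxyphenoxy}benzene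
Product: 16 4-(3,5-dihydroxyphenoxy)-5-{4-[2,4-dihydroxy-6-(2,4,6-trihydroxyphenoxy)phenoxy]-2,6-dihydroxyphenoxy}benzene-1,3-diol (CNP0018313.0)
Conditions: BBr3 (about 3 equiv per OMe), CH2Cl2, −78 °C to rt, Ar; then ice-water, EtOAc
Reagents that add atoms: none
Why: Each methoxy oxygen binds BBr3 and bromide attacks the methyl carbon (SN2), which cleaves all eleven methyl ethers, while the four diaryl ethers offer no sp3 carbon and stay intact. The acidic, oxygen-free work-up keeps the polyphenol protonated and unoxidised.

## Compound list

1 | 2,6-dichloro-1,4-benzoquinone | O=C1C=C(Cl)C(=O)C(Cl)=C1 | starting material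
2 | 4-bromo-2,6-dimethoxyphenol (ring C phenol) | COc1cc(Br)cc(OC)c1O | starting material
3 | 2-chloro-6-methoxy-1,4-benzoquinone | COC1=CC(=O)C=C(Cl)C1=O | intermediate
4 | 2-(4-bromo-2,6-dimethoxyphenoxy)-6-methoxy-1,4-benzoquinone (ring B as quinone, joined to ring C) | COC1=CC(=O)C=C(Oc2c(OC)cc(Br)cc2OC)C1=O | intermediate
5 | 2-(4-bromo-2,6-dimethoxyphenoxy)-6-methoxybenzene-1,4-diol | COc1cc(O)cc(Oc2c(OC)cc(Br)cc2OC)c1O | intermediate
6 | 2-(4-bromo-2,6-dimethoxyphenoxy)-4,6-dimethoxyphenol | COc1cc(OC)cc(Oc2c(OC)cc(Br)cc2OC)c1O | intermediate
7 | 3,5-dimethoxyphenylboronic acid | COc1cc(OC)cc(B(O)O)c1 | starting material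
8 | 1-(4-bromo-2,6-dimethoxyphenoxy)-2-(3,5-dimethoxyphenoxy)-3,5-dimethoxybenzene (A–B–C bromide) | COc1cc(OC)cc(Oc2c(OC)cc(OC)cc2Oc2c(OC)cc(Br)cc2OC)c1 | intermediate
9 | 2,6-dibromo-1,4-benzoquinone | O=C1C=C(Br)C(=O)C(Br)=C1 | starting material
10 | 2,4,6-trimethoxyphenol (ring E phenol) | COc1cc(OC)c(O)c(OC)c1 | starting material
11 | 2-bromo-6-methoxy-1,4-benzoquinone | COC1=CC(=O)C=C(Br)C1=O | intermediate
12 | 2-methoxy-6-(2,4,6-trimethoxyphenoxy)-1,4-benzoquinone | COC1=CC(=O)C=C(Oc2c(OC)cc(OC)cc2OC)C1=O | intermediate
13 | 2-methoxy-6-(2,4,6-trimethoxyphenoxy)benzene-1,4-diol | COc1cc(O)cc(Oc2c(OC)cc(OC)cc2OC)c1O | intermediate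
14 | 2,4-dimethoxy-6-(2,4,6-trimethoxyphenoxy)phenol (D–E phenol) | COc1cc(OC)cc(Oc2c(OC)cc(OC)cc2OC)c1O | intermediate
15 | 2-(3,5-dimethoxyphenoxy)-1,5-dimethoxy-3-{4-[2,4-dimethoxy-6-(2,4,6-trimethoxyphenoxy)phenoxy]-2,6-dimethoxyphenoxy}benzene (undeca-O-methyl ether of 16) | COc1cc(OC)cc(Oc2c(OC)cc(OC)cc2Oc2c(OC)cc(Oc3c(OC)cc(OC)cc3Oc3c(OC)cc(OC)cc3OC)cc2OC)c1 | intermediate
16 | 4-(3,5-dihydroxyphenoxy)-5-{4-[2,4-dihydroxy-6-(2,4,6-trihydroxyphenoxy)phenoxy]-2,6-dihydroxyphenoxy}benzene-1,3-diol (CNP0018313.0) | Oc1cc(O)cc(Oc2c(O)cc(O)cc2Oc2c(O)cc(Oc3c(O)cc(O)cc3Oc3c(O)cc(O)cc3O)cc2O)c1 | target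

## Step count and least certain steps

Total: 9 steps. Longest linear sequence: 6 steps (steps 1, 2, 3, 4, 8, 9); the D–E branch (steps 5, 6, 7) joins at step 8. Compounds 1, 2, 7, 9 and 10 are catalogue compounds.

Step 1 (key step; step 5 is the same reaction type, run on 9). Most likely failures: conjugate addition at the unsubstituted C3 or C5 followed by redox exchange with unreacted quinone, a second methoxylation, or electron transfer from the phenoxide to the quinone, each of which erodes the two-fold halide displacement. Fallback, from 2 back to 4, without a haloquinone: 2 displaces the fluoride ortho to the nitro group of 1-fluoro-3-methoxy-2-nitrobenzene (K2CO3, DMF, 80 °C; SNAr) to give 5-bromo-1,3-dimethoxy-2-(3-methoxy-2-nitrophenoxy)benzene F1. Reduction with Fe and NH4Cl in aqueous EtOH, which spares the aryl bromide, gives 2-(4-bromo-2,6-dimethoxyphenoxy)-6-methoxyaniline F2. Teuber oxidation of this para-unsubstituted aniline with (KSO3)2NO in phosphate-buffered aqueous acetone, with hydrolysis of the quinone imine, returns to 4.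

Step 4. Most likely failure: slow C–O bond formation at the crowded copper phenoxide, so that protodeboronation and homocoupling of 7 and copper-mediated oxidation of the electron-rich phenol 6 take over. Fallback, from 6 back to 8, metal-free by ligand coupling on iodine: 1-iodo-3,5-dimethoxybenzene is oxidised with mCPBA and TsOH·H2O in MeCN and trapped with 1,3,5-trimethoxybenzene to give (3,5-dimethoxyphenyl)(2,4,6-trimethoxyphenyl)iodonium 4-methylbenzenesulfonate F3. The potassium phenoxide of 6 (KOt-Bu, THF, rt to 40 °C) is arylated by F3 with transfer of the 3,5-dimethoxyphenyl group, the trimethoxyphenyl group staying on iodine, to give 8.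

Step 8. Most likely failure: sluggish coupling of the di-ortho-substituted phenoxide at 95 °C, giving time for hydrodebromination of 8 and oxidative degradation of 14. Fallback, from 8 and 14 back to 15, by elimination–addition without copper: KOt-Bu in DMSO at about 100 °C with excess 14 removes HBr across C3–C4 of ring C. The phenoxide of 14 should add to the resulting aryne at C4, the carbon remote from the C2 methoxy group, which places the transient carbanion next to that methoxy group and gives the same connectivity as direct substitution. No new intermediate is isolated.

Step 9. Most likely failure: incomplete cleavage of the eleven ethers, leaving partial methyl ethers that are hard to separate from the free polyphenol, together with air oxidation during isolation. Fallback, from 15 back to 16, through a purifiable derivative: the crude product of the BBr3 cleavage is acetylated (Ac2O, pyridine) to the undeca-acetate of 16 F4, which can be chromatographed on silica. Methanolysis with HCl in degassed MeOH (from catalytic AcCl) at rt then releases 16.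

Step 3 (step 7 is the same operation on 13). Most likely failure: over-alkylation to the dimethyl ether and base-promoted re-oxidation of the hydroquinone, so that selectivity for the C4 hydroxyl is lost. Fallback, from 5 back to 6, by exhaustive methylation and selective cleavage: excess MeI and K2CO3 in DMF give 5-bromo-1,3-dimethoxy-2-(2,3,5-trimethoxyphenoxy)benzene F5. BCl3 in CH2Cl2 at −20 °C should then cleave only the methoxy group on C1 of ring B, the one forced out of the ring plane between two ortho oxygens, to give 6.

## Further compounds

F1 | step 1 | 5-bromo-1,3-dimethoxy-2-(3-methoxy-2-nitrophenoxy)benzene | COc1cccc(Oc2c(OC)cc(Br)cc2OC)c1[N+](=O)[O-]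
F2 | step 1 | 2-(4-bromo-2,6-dimethoxyphenoxy)-6-methoxyaniline | COc1cccc(Oc2c(OC)cc(Br)cc2OC)c1N
F3 | step 4 | (3,5-dimethoxyphenyl)(2,4,6-trimethoxyphenyl)iodonium 4-methylbenzenesulfonate | COc1cc(OC)cc([I+]c2c(OC)cc(OC)cc2OC)c1.Cc1ccc(S(=O)(=O)[O-])cc1
F0 | step 8 | none | none
F4 | step 9 | undeca-acetate of 16 | CC(=O)Oc1cc(OC(C)=O)cc(Oc2c(OC(C)=O)cc(OC(C)=O)cc2Oc2c(OC(C)=O)cc(Oc3c(OC(C)=O)cc(OC(C)=O)cc3Oc3c(OC(C)=O)cc(OC(C)=O)cc3OC(C)=O)cc2OC(C)=O)c1
F5 | step 3 | 5-bromo-1,3-dimethoxy-2-(2,3,5-trimethoxyphenoxy)benzene | COc1cc(OC)c(OC)c(Oc2c(OC)cc(Br)cc2OC)c1
A1 | alternative 1 | pentamer with ring E as diethyl 2,4,6-trihydroxybenzene-1,3-dicarboxylate, rings A to D octa-O-methyl | CCOC(=O)c1c(O)c(Oc2cc(OC)cc(OC)c2Oc2cc(OC)c(Oc3cc(OC)cc(OC)c3Oc3cc(OC)cc(OC)c3)c(OC)c2)c(O)c(C(=O)OCC)c1O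
A2 | alternative 1 | diethyl 2-aryloxymalonate of the octa-O-methyl A–D tetramer (malonate on the C6 oxygen of ring D) | CCOC(=O)C(Oc1cc(OC)cc(OC)c1Oc1cc(OC)c(Oc2cc(OC)cc(OC)c2Oc2cc(OC)cc(OC)c2)c(OC)c1)C(=O)OCC
A3 | alternative 1 | diethyl 3-oxopentanedioate | CCOC(=O)CC(=O)CC(=O)OCC
A4 | alternative 2 | pentamer tris(acetate), acetoxy on C4 of rings B, D and E | COc1cc(OC)cc(Oc2c(OC)cc(OC(C)=O)cc2Oc2c(OC)cc(Oc3c(OC)cc(OC(C)=O)cc3Oc3c(OC)cc(OC(C)=O)cc3OC)cc2OC)c1
A5 | alternative 2 | pentamer tris(methyl ketone), acetyl on C4 of rings B, D and E | COc1cc(OC)cc(Oc2c(OC)cc(C(C)=O)cc2Oc2c(OC)cc(Oc3c(OC)cc(C(C)=O)cc3Oc3c(OC)cc(C(C)=O)cc3OC)cc2OC)c1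
A6 | alternative 3 | 5-[2-(benzyloxy)-4,6-dimethoxyphenoxy]benzene-1,3-diol | Oc1cc(O)cc(Oc2c(OC)cc(OC)cc2OCc2ccccc2)c1
A7 | alternative 3 | 4-[2-(benzyloxy)-4,6-dimethoxyphenoxy]-6-methyl-2H-pyran-2-one | CC1=CC(Oc2c(OC)cc(OC)cc2OCc2ccccc2)=CC(=O)O1
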